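Ring A is the 3-hydroxy-4-aryloxyphenyl ring and ring B the 3-aryloxy-4,5-dihydroxyphenyl ring; positions count from the ring carbon that bears the side chain.
Enabling feature: each quaternary carbon is bonded to C1 of an arene and to a CH3 group. It is therefore a masked 1-arylethyl carbamate whose C–H can become C–chain and whose C–O can become C–B.
Cuts, in retrosynthetic order: the O-protecting groups; both C(quaternary)–CH=CH2 bonds; both C(quaternary)–CH2 bonds to the C11 chains (one flask); the ether bond from O on C4 of ring A to C3 of ring B; the CH2–CH2 bond next to boron in the chain boronate.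
Forward: no ring is formed, and both arenes come from acetovanillone. Ring B is iodinated, masked, reduced and carbamoylated, then etherified with acetovanillone while ring A is still a ketone; ring A is then reduced and carbamoylated. Both chains, both vinyl groups and the deprotection follow.
Stereochemistry: enantiomeric RuCl(TsDPEN)(p-cymene) catalysts set the S carbinol (ring B) and the R carbinol (ring A). Lithiation (retention), borylation (retention), 1,2-shift (inversion at carbon) and Zweifel vinylation (retention) carry them into the S and R quaternary centres.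

Key step: step 9

Assumption: commercial geranyl bromide is taken as the pure E isomer, because its alkene geometry passes unchanged into both chains.

Step 1
Reactants: 1 acetovanillone (1-(4-hydroxy-3-methoxyphenyl)ethanone)
Product: 2 5-iodoacetovanillone (1-(4-hydroxy-3-iodo-5-methoxyphenyl)ethanone)
Conditions: NIS, CF3CO2H (cat.), MeCN, rt
Reagents that add atoms: N-iodosuccinimide, O=C1CCC(=O)N1I
Why: In this electrophilic aromatic iodination the free phenol directs to its only open ortho position, because the para position carries the acetyl group and the other ortho position the methoxy group.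

Step 2
Reactants: 2 5-iodoacetovanillone
Product: 3 1-[3-iodo-5-methoxy-4-(methoxymethoxy)phenyl]ethanone
Conditions: MOMCl, i-Pr2NEt, CH2Cl2, 0 °C → rt
Reagents that add atoms: chloromethyl methyl ether, COCCl
Why: Williamson-type O-alkylation of the acidic phenol gives an acetal that withstands base, copper catalysis and organolithium reagents and, with both ortho positions occupied, cannot direct a ring lithiation later.

Step 3
Reactants: 3 1-[3-iodo-5-methoxy-4-(methoxymethoxy)phenyl]ethanone
Product: 4 (1S)-1-[3-iodo-5-methoxy-4-(methoxymethoxy)phenyl]ethan-1-ol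
Conditions: RuCl[(S,S)-TsDPEN](p-cymene) (1 mol %), HCO2H/Et3N (5:2), CH2Cl2, 30 °C
Reagents that add atoms: none
Why: In the Noyori–Ikariya asymmetric transfer hydrogenation the (S,S)-ligated ruthenium hydride delivers hydrogen to the Re face of the aryl methyl ketone through the arene-stabilised six-membered transition state, which sets the S carbinol and leaves the aryl iodide and the acetal untouched.

Step 4
Reactants: 4 (1S)-1-[3-iodo-5-methoxy-4-(methoxymethoxy)phenyl]ethan-1-ol
Product: 5 (1S)-1-[3-iodo-5-methoxy-4-(methoxymethoxy)phenyl]ethyl N,N-diisopropylcarbamate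
Conditions: i-Pr2NCOCl, Et3N, CH2Cl2, reflux
Reagents that add atoms: N,N-diisopropylcarbamoyl chloride, CC(C)N(C(C)C)C(=O)Cl
Why: O-Carbamoylation takes place at oxygen only, so the S centre is not touched, and the hindered carbamate is the standard directing and leaving group for benzylic lithiation–borylation.

Step 5
Reactants: 5 (1S)-1-[3-iodo-5-methoxy-4-(methoxymethoxy)phenyl]ethyl N,N-diisopropylcarbamate; 1 acetovanillone
Product: 6 (1S)-1-[3-(4-acetyl-2-methoxyphenoxy)-5-methoxy-4-(methoxymethoxy)phenyl]ethyl N,N-diisopropylcarbamate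
Conditions: 1 (1.5 equiv), CuI (10 mol %), N,N-dimethylglycine hydrochloride (30 mol %), Cs2CO3, 1,4-dioxane, 95 °C, Ar
Reagents that add atoms: none
Why: In this ligand-accelerated Ullmann diaryl ether synthesis, ring A enters as the ketone so that no para-phenoxide ever faces a benzylic carbamate, which it would expel as a quinone methide, and no free phenol competes in a carbamoylation.

Step 6
Reactants: 6 keto carbamate
Product: 7 (1S)-1-{3-[4-[(1R)-1-hydroxyethyl]-2-methoxyphenoxy]-5-methoxy-4-(methoxymethoxy)phenyl}ethyl N,N-diisopropylcarbamate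
Conditions: RuCl[(R,R)-TsDPEN](p-cymene) (1 mol %), HCO2H/Et3N (5:2), CH2Cl2, 35 °C
Reagents that add atoms: none
Why: The Noyori–Ikariya asymmetric transfer hydrogenation with the enantiomeric catalyst delivers hydrogen to the Si face and sets the R carbinol on ring A under pure catalyst control, since the S centre on ring B is too remote to interfere.

Step 7
Reactants: 7 hydroxy carbamate
Product: 8 heterochiral bis-carbamate (1S)-1-{3-[4-[(1R)-1-(diisopropylcarbamoyloxy)ethyl]-2-methoxyphenoxy]-5-methoxy-4-(methoxymethoxy)phenyl}ethyl N,N-diisopropylcarbamate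
Conditions: i-Pr2NCOCl, Et3N, CH2Cl2, reflux
Reagents that add atoms: N,N-diisopropylcarbamoyl chloride, CC(C)N(C(C)C)C(=O)Cl
Why: The same O-carbamoylation as in step 4 acylates the only free hydroxyl group without touching either C–O stereocentre.

Step 8
Reactants: 9 geranyl bromide; 10 bis[(pinacolato)boryl]methane
Product: 12 homogeranyl pinacol boronate (2-[(3E)-4,8-dimethylnona-3,7-dien-1-yl]-4,4,5,5-tetramethyl-1,3,2-dioxaborolane), via sodium borylmethanide 11 (not isolated)
Conditions: 10, NaOt-Bu, THF, 0 °C; then 9, 0 °C → rt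
Reagents that add atoms: none
Why: In this alkoxide-induced deborylative alkylation of a geminal bis(boronate), tert-butoxide adds to one boron and releases the boron-stabilised carbanion 11, which displaces the primary allylic bromide in SN2 fashion with the E alkene intact, whereas deprotonation with an amide base would have kept both boron atoms.

Step 9
Reactants: 8 heterochiral bis-carbamate; 12 homogeranyl pinacol boronate (two molecules enter)
Product: 15 bis(tertiary benzylic pinacol boronate) carrying both C11 chains (R at ring A; S at ring B), via dilithiated bis-carbamate 13 (not isolated), via dilithium bis-boronate complex 14 (not isolated)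
Conditions: s-BuLi (2.6 equiv), Et2O, −78 °C, 1 h; 12 (3.0 equiv), −78 °C, 2 h; MgBr2 in MeOH (1 M), −78 °C → rt, 16 h
Reagents that add atoms: none
Why: s-BuLi, held by each carbamate carbonyl, removes the two benzylic hydrogens with retention to give the configurationally stable dilithio species 13, and 12 captures each C–Li bond with retention to give the bis-boronate complex 14. On warming, each homogeranyl CH2 shifts from boron to carbon antiperiplanar to the departing carbamate, so inversion at carbon places the chain where hydrogen stood and boron where oxygen stood. The closest known reaction is the lithiation–borylation of enantioenriched secondary benzylic carbamates, a stereospecific 1,2-metallate rearrangement of the Matteson type, used here at two independent sites of one molecule, and no ring closes. The R centre at ring A derives only from the R carbinol and the S centre at ring B only from the S carbinol. MgBr2 in MeOH speeds the migration and protonates any carbanion released by reversal of boronate formation, which protects the stereochemical fidelity. The step needs benzylic rather than ring lithiation, and this is secured because the acetal on ring B has no free ortho position, methoxy and aryloxy are weak directors at −78 °C in Et2O without a diamine, and the remote trisubstituted alkenes of 12 are inert.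

Step 10
Reactants: 15 bis(tertiary benzylic pinacol boronate)
Product: 18 bis-vinyl compound with two methyl ethers plus one MOM ether (R at ring A; S at ring B), via bis(vinylboronate) complex 16 (not isolated), via bis(beta-iodoalkyl) boronic ester 17 (not isolated)
Conditions: vinyllithium (from tetravinylstannane, n-BuLi), THF, −78 °C → rt; I2, THF, −78 °C; NaOMe, MeOH, −78 °C → rt
Reagents that add atoms: vinyllithium, [Li]C=C (made in the flask from tetravinylstannane, C=C[Sn](C=C)(C=C)C=C, and n-BuLi)
Why: In the Zweifel olefination vinyllithium adds to each boron, iodine activates the vinyl group for a 1,2-shift of the tertiary benzylic carbon with retention, and methoxide triggers anti elimination of boron and iodide, so both quaternary centres keep their configuration.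

Step 11
Reactants: 18 bis-vinyl compound
Product: 19 bis-phenol that keeps the MOM ether on O4 of ring B
Conditions: NaSEt (excess), DMF, 130 °C, Ar; aqueous work-up
Reagents that add atoms: none
Why: SN2 demethylation of aryl methyl ethers by thiolate is proven on aryl methyl ethers that carry prenyl-type alkenes, it leaves alkenes, quaternary centres and the diaryl ether alone, and it is run before acetal removal so that no catecholate dianion has to form.

Step 12
Reactants: 19 bis-phenol MOM ether
Product: 20 CNP0230356.1 (5-[(3S,6E)-3,7,11-trimethyldodeca-1,6,10-trien-3-yl]-3-{2-hydroxy-4-[(3R,6E)-3,7,11-trimethyldodeca-1,6,10-trien-3-yl]phenoxy}benzene-1,2-diol)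
Conditions: p-TsOH·H2O (cat.), MeOH, 40 °C, Ar
Reagents that add atoms: none
Why: Acid-catalysed transacetalisation of the aryl MOM ether to methanol needs only mild sulfonic acid catalysis, which should spare the trisubstituted alkenes, none of which sits ortho to a phenol, so no chroman can form.

Compound list
1 | acetovanillone | CC(=O)c1ccc(O)c(OC)c1 | starting material
2 | 5-iodoacetovanillone | CC(=O)c1cc(I)c(O)c(OC)c1 | intermediate
3 | 1-[3-iodo-5-methoxy-4-(methoxymethoxy)phenyl]ethanone | CC(=O)c1cc(I)c(OCOC)c(OC)c1 | intermediate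
4 | (1S)-1-[3-iodo-5-methoxy-4-(methoxymethoxy)phenyl]ethan-1-ol | COCOc1c(I)cc(cc1OC)[C@H](C)O | intermediate
5 | (1S)-1-[3-iodo-5-methoxy-4-(methoxymethoxy)phenyl]ethyl N,N-diisopropylcarbamate | COCOc1c(I)cc(cc1OC)[C@H](C)OC(=O)N(C(C)C)C(C)C | intermediate
6 | diaryl ether, ring A acetyl, ring B (S)-carbamate | COc1cc(C(C)=O)ccc1Oc1cc([C@H](C)OC(=O)N(C(C)C)C(C)C)cc(OC)c1OCOC | intermediate
7 | diaryl ether, ring A (R)-carbinol, ring B (S)-carbamate | COc1cc([C@@H](C)O)ccc1Oc1cc([C@H](C)OC(=O)N(C(C)C)C(C)C)cc(OC)c1OCOC | intermediate
8 | heterochiral bis(N,N-diisopropylcarbamate), R at ring A, S at ring B | COc1cc([C@@H](C)OC(=O)N(C(C)C)C(C)C)ccc1Oc1cc([C@H](C)OC(=O)N(C(C)C)C(C)C)cc(OC)c1OCOC | intermediate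
9 | geranyl bromide | CC(C)=CCC/C(C)=C/CBr | starting material
10 | bis[(pinacolato)boryl]methane | CC1(C)OB(CB2OC(C)(C)C(C)(C)O2)OC1(C)C | starting material
11 | sodium (4,4,5,5-tetramethyl-1,3,2-dioxaborolan-2-yl)methanide | [Na]CB1OC(C)(C)C(C)(C)O1 | intermediate
12 | homogeranyl pinacol boronate | CC1(C)OB(CC/C=C(\C)CCC=C(C)C)OC1(C)C | intermediate
13 | dilithiated bis-carbamate, R at ring A, S at ring B | COc1cc([C@@]([Li])(C)OC(=O)N(C(C)C)C(C)C)ccc1Oc1cc([C@]([Li])(C)OC(=O)N(C(C)C)C(C)C)cc(OC)c1OCOC | intermediate
14 | dilithium bis-boronate complex, R at ring A, S at ring B | COc1cc([C@@]([B-]2(CC/C=C(\C)CCC=C(C)C)OC(C)(C)C(C)(C)O2)(C)OC(=O)N(C(C)C)C(C)C)ccc1Oc1cc([C@]([B-]2(CC/C=C(\C)CCC=C(C)C)OC(C)(C)C(C)(C)O2)(C)OC(=O)N(C(C)C)C(C)C)cc(OC)c1OCOC.[Li+].[Li+] | intermediate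
15 | bis(tertiary benzylic pinacol boronate), R at ring A, S at ring B | COc1cc([C@@](C)(B2OC(C)(C)C(C)(C)O2)CC/C=C(\C)CCC=C(C)C)ccc1Oc1cc([C@](C)(B2OC(C)(C)C(C)(C)O2)CC/C=C(\C)CCC=C(C)C)cc(OC)c1OCOC | intermediate
16 | dilithium bis(vinylboronate) complex | COc1cc([C@@](C)([B-]2(C=C)OC(C)(C)C(C)(C)O2)CC/C=C(\C)CCC=C(C)C)ccc1Oc1cc([C@](C)([B-]2(C=C)OC(C)(C)C(C)(C)O2)CC/C=C(\C)CCC=C(C)C)cc(OC)c1OCOC.[Li+].[Li+] | intermediate
17 | bis(2-iodo-1-borylethyl) compound, boron-bearing CH centres unassigned and lost on elimination | COc1cc([C@@](C)(C(CI)B2OC(C)(C)C(C)(C)O2)CC/C=C(\C)CCC=C(C)C)ccc1Oc1cc([C@](C)(C(CI)B2OC(C)(C)C(C)(C)O2)CC/C=C(\C)CCC=C(C)C)cc(OC)c1OCOC | intermediate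
18 | bis-vinyl compound, two OMe and one OMOM, R at ring A, S at ring B | COc1cc([C@@](C)(C=C)CC/C=C(\C)CCC=C(C)C)ccc1Oc1cc([C@](C)(C=C)CC/C=C(\C)CCC=C(C)C)cc(OC)c1OCOC | intermediate
19 | bis-phenol, MOM ether on O4 of ring B | Oc1cc([C@@](C)(C=C)CC/C=C(\C)CCC=C(C)C)ccc1Oc1cc([C@](C)(C=C)CC/C=C(\C)CCC=C(C)C)cc(O)c1OCOC | intermediate
20 | CNP0230356.1 | C=C[C@@](C)(CC/C=C(\C)CCC=C(C)C)c1ccc(Oc2cc([C@](C)(C=C)CC/C=C(\C)CCC=C(C)C)cc(O)c2O)c(O)c1 | target

Total step count: 12. Longest linear sequence: 11 (steps 1–7 and 9–12); step 8 is a one-step side branch.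

Steps most likely to fail

Step 9.
- Risk: The second deprotonation may stall, or the dilithio species may precipitate. Some ring metalation may compete, and boronate formation may partly reverse on warming. Any of these would leave one site unhomologated or erode the configuration at one centre.
- Fallback: the two centres are built one after the other, each by the single-site operations.
- The fallback sets out from 7. The ring A alcohol is silylated (TBSCl, imidazole, DMF) to the tert-butyldimethylsilyl ether F1.
- Single lithiation–borylation at ring B (s-BuLi, Et2O, −78 °C; 12; MgBr2 in MeOH) should give the ring B tertiary boronate F2, and Zweifel vinylation the ring B vinyl compound F3.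
- n-Bu4NF frees the ring A alcohol F4, which is carbamoylated to the ring A carbamate F5.
- A second single lithiation–borylation gives the ring A tertiary boronate F6, whose Zweifel vinylation comes back to the route at 18.

Step 5.
- Risk: C–O bond formation may be slow, because the para-acetyl phenoxide is a weak nucleophile and the iodide is electron-rich and ortho-substituted. Protodeiodination and base-induced condensation of the ketone could then take over.
- Fallback: the polarity of the ether synthesis is reversed, so that the acetyl group activates instead of hampering.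
- The fallback sets out from 5. Copper-catalysed hydroxylation (CuI, 1,10-phenanthroline, KOH, DMSO–H2O, 100 °C) gives the ring B phenol F7.
- F7 displaces fluoride from commercial 4-fluoro-3-methoxyacetophenone (CC(=O)c1ccc(F)c(OC)c1) by SNAr (K2CO3, DMSO, 110 °C) and comes back to the route at 6.

Step 11.
- Risk: Cleavage of the second methyl ether may remain incomplete. The acetal may be lost early, which would turn ring B into a slowly reacting catecholate. The electron-rich phenoxides may oxidise at 130 °C on the most advanced material.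
- Fallback: the methyl ethers are exchanged for silyl ethers before the chains are attached.
- The fallback sets out from 8. LiPPh2 (THF, rt) removes both methyl groups to give the bis-phenol bis-carbamate F8. Both new phenoxides are meta to the benzylic carbamates, so no quinone methide can form as long as the acetal stays in place.
- TIPSCl and imidazole in DMF give the bis(triisopropylsilyl) ether F9.
- The twofold lithiation–borylation with 12 gives the bis-silyl bis-boronate F10, and the twofold Zweifel vinylation the bis-silyl bis-vinyl compound F11.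
- n-Bu4NF at 0 °C then comes back to the route at 19.

Further compounds
F1 | step 9 | ring A (R)-tert-butyldimethylsilyl ether, ring B (S)-carbamate | COc1cc([C@@H](C)O[Si](C)(C)C(C)(C)C)ccc1Oc1cc([C@H](C)OC(=O)N(C(C)C)C(C)C)cc(OC)c1OCOC
F2 | step 9 | ring A (R)-silyl ether, ring B (S)-tertiary pinacol boronate | COc1cc([C@@H](C)O[Si](C)(C)C(C)(C)C)ccc1Oc1cc([C@](C)(B2OC(C)(C)C(C)(C)O2)CC/C=C(\C)CCC=C(C)C)cc(OC)c1OCOC
F3 | step 9 | ring A (R)-silyl ether, ring B (S)-vinyl quaternary centre | COc1cc([C@@H](C)O[Si](C)(C)C(C)(C)C)ccc1Oc1cc([C@](C)(C=C)CC/C=C(\C)CCC=C(C)C)cc(OC)c1OCOC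
F4 | step 9 | ring A (R)-carbinol, ring B (S)-vinyl quaternary centre | COc1cc([C@@H](C)O)ccc1Oc1cc([C@](C)(C=C)CC/C=C(\C)CCC=C(C)C)cc(OC)c1OCOC
F5 | step 9 | ring A (R)-carbamate, ring B (S)-vinyl quaternary centre | COc1cc([C@@H](C)OC(=O)N(C(C)C)C(C)C)ccc1Oc1cc([C@](C)(C=C)CC/C=C(\C)CCC=C(C)C)cc(OC)c1OCOC
F6 | step 9 | ring A (R)-tertiary pinacol boronate, ring B (S)-vinyl quaternary centre | COc1cc([C@@](C)(B2OC(C)(C)C(C)(C)O2)CC/C=C(\C)CCC=C(C)C)ccc1Oc1cc([C@](C)(C=C)CC/C=C(\C)CCC=C(C)C)cc(OC)c1OCOC
F7 | step 5 | (1S)-1-[3-hydroxy-5-methoxy-4-(methoxymethoxy)phenyl]ethyl N,N-diisopropylcarbamate | COCOc1c(O)cc(cc1OC)[C@H](C)OC(=O)N(C(C)C)C(C)C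
F8 | step 11 | bis-phenol bis-carbamate, R at ring A, S at ring B | Oc1cc([C@@H](C)OC(=O)N(C(C)C)C(C)C)ccc1Oc1cc([C@H](C)OC(=O)N(C(C)C)C(C)C)cc(O)c1OCOC
F9 | step 11 | bis(triisopropylsilyl) ether bis-carbamate | CC(C)[Si](C(C)C)(C(C)C)Oc1cc([C@@H](C)OC(=O)N(C(C)C)C(C)C)ccc1Oc1cc([C@H](C)OC(=O)N(C(C)C)C(C)C)cc(O[Si](C(C)C)(C(C)C)C(C)C)c1OCOC
F10 | step 11 | bis(triisopropylsilyl) ether bis(tertiary pinacol boronate) | CC(C)[Si](C(C)C)(C(C)C)Oc1cc([C@@](C)(B2OC(C)(C)C(C)(C)O2)CC/C=C(\C)CCC=C(C)C)ccc1Oc1cc([C@](C)(B2OC(C)(C)C(C)(C)O2)CC/C=C(\C)CCC=C(C)C)cc(O[Si](C(C)C)(C(C)C)C(C)C)c1OCOC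
F11 | step 11 | bis(triisopropylsilyl) ether bis-vinyl compound | CC(C)[Si](C(C)C)(C(C)C)Oc1cc([C@@](C)(C=C)CC/C=C(\C)CCC=C(C)C)ccc1Oc1cc([C@](C)(C=C)CC/C=C(\C)CCC=C(C)C)cc(O[Si](C(C)C)(C(C)C)C(C)C)c1OCOC
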